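## Retrosynthetic overview

1. Daphnodorin D2 (28) comes from its hexabenzyl ether 27 by one neutral hydrogenolysis. Ring labels: flavone rings A (phloroglucinol), C (pyranone), B (aryl); flavan rings D (phloroglucinol), F (pyran), E (aryl).
2. Ring C is formed last, by Baker–Venkataraman acyl transfer and cyclodehydration of the 2-hydroxydeoxybenzoin 23 with 4-(benzyloxy)benzoyl chloride 24; 23 comes from flavan-8-ylacetaldehyde 16 and an arylcerium reagent made from 18.
3. Aldehyde 16 comes from 8-allylflavan 14; ring F is formed first, by Mitsunobu closure (inversion) of the (R)-carbinol 13, whose centre is set by Noyori transfer hydrogenation.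
4. Key C–C bond (flavan C3–C4): intermolecular Claisen–Schmidt aldol condensation of aldehyde 7 with 4'-benzyloxyacetophenone 8.
5. Aldehyde 7 comes from 2,4,6-trihydroxybenzaldehyde 1 by dibenzylation, O-allylation, aromatic Claisen rearrangement (places the future C8 carbon substituent) and re-allylation.

Assumption: the given structure fixes only C2 of the flavan unit as (S); the hindered aryl–chromone bond is not assigned, so no control of that axis is attempted.

## Route

Step 1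
Reactants: 1 2,4,6-trihydroxybenzaldehyde
Product: 2 2,4-bis(benzyloxy)-6-hydroxybenzaldehyde
Conditions: BnBr (2.1 equiv), K2CO3 (2.2 equiv), DMF, 0 °C to rt
Reagents that add atoms: benzyl bromide BrCc1ccccc1
Why: Williamson etherification benzylates the para and one ortho phenoxide, while the last ortho OH, hydrogen-bonded to the formyl group, is too weakly nucleophilic to react with only two equivalents of halide.

Step 2
Reactants: 2 2,4-bis(benzyloxy)-6-hydroxybenzaldehyde; 3 allyl bromide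
Product: 4 2-(allyloxy)-4,6-bis(benzyloxy)benzaldehyde
Conditions: K2CO3, DMF, 60 °C
Reagents that add atoms: none
Why: Williamson O-allylation of the remaining chelated phenol proceeds with mild heating and installs the allyl group for the sigmatropic shift.

Step 3
Reactants: 4 2-(allyloxy)-4,6-bis(benzyloxy)benzaldehyde
Product: 6 3-allyl-4,6-bis(benzyloxy)-2-hydroxybenzaldehyde, via ortho-dienone 5 (not isolated)
Conditions: N,N-diethylaniline, 195 °C, sealed tube
Reagents that add atoms: none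
Why: In this aromatic Claisen rearrangement the [3,3] shift can end only at the one ortho carbon that carries hydrogen (the other carries CHO), and enolisation of 5 restores the phenol, so the carbon substituent lands at the future C8 without regiochemical ambiguity.

Step 4
Reactants: 6 3-allyl-4,6-bis(benzyloxy)-2-hydroxybenzaldehyde; 3 allyl bromide
Product: 7 3-allyl-2-(allyloxy)-4,6-bis(benzyloxy)benzaldehyde
Conditions: K2CO3, DMF, 60 °C
Reagents that add atoms: none
Why: Williamson re-allylation masks the future pyran oxygen as an ether that zerovalent palladium removes later, so the aldehyde is not deactivated as a phenoxide in the aldol step.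

Step 5
Reactants: 7 3-allyl-2-(allyloxy)-4,6-bis(benzyloxy)benzaldehyde; 8 1-[4-(benzyloxy)phenyl]ethan-1-one
Product: 10 (E)-3-[3-allyl-2-(allyloxy)-4,6-bis(benzyloxy)phenyl]-1-[4-(benzyloxy)phenyl]prop-2-en-1-one, via aldol adduct 9 (not isolated)
Conditions: KOH (50% aq.), EtOH/THF, rt, 24–48 h
Reagents that add atoms: none
Why: In this Claisen–Schmidt crossed aldol condensation only ketone 8 can form an enolate and only aldehyde 7 can accept it, and E1cB loss of water from 9 gives the E-enone, which creates the C3–C4 bond of the future flavan and joins ring E to ring D.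

Step 6
Reactants: 10 (E)-3-[3-allyl-2-(allyloxy)-4,6-bis(benzyloxy)phenyl]-1-[4-(benzyloxy)phenyl]prop-2-en-1-one
Product: 11 3-[3-allyl-2-(allyloxy)-4,6-bis(benzyloxy)phenyl]-1-[4-(benzyloxy)phenyl]propan-1-one
Conditions: [(Ph3P)CuH]6 (0.5 equiv), H2O (5 equiv), degassed toluene, rt; aq. NH4Cl work-up
Reagents that add atoms: none
Why: Copper hydride 1,4-reduction (Stryker conjugate reduction) saturates only the enone double bond and leaves the isolated allyl alkenes, the benzyl ethers and the ketone untouched.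

Step 7
Reactants: 11 3-[3-allyl-2-(allyloxy)-4,6-bis(benzyloxy)phenyl]-1-[4-(benzyloxy)phenyl]propan-1-one
Product: 12 (1R)-3-[3-allyl-2-(allyloxy)-4,6-bis(benzyloxy)phenyl]-1-[4-(benzyloxy)phenyl]propan-1-ol
Conditions: RuCl[(R,R)-TsDPEN](p-cymene) (2 mol %), HCO2H/Et3N (5:2), CH2Cl2, 30 °C
Reagents that add atoms: none
Why: In this Noyori asymmetric transfer hydrogenation the (R,R)-TsDPEN ruthenium hydride delivers hydride to the Si face of the aryl ketone through the usual six-membered transition state, setting the (R) carbinol (typically above 95% ee for aryl alkyl ketones) without touching the allyl groups.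

Step 8
Reactants: 12 (1R)-3-[3-allyl-2-(allyloxy)-4,6-bis(benzyloxy)phenyl]-1-[4-(benzyloxy)phenyl]propan-1-ol
Product: 13 2-allyl-3,5-bis(benzyloxy)-6-[(3R)-3-[4-(benzyloxy)phenyl]-3-hydroxypropyl]phenol
Conditions: Pd(PPh3)4 (5 mol %), morpholine (10 equiv), THF, rt
Reagents that add atoms: none
Why: In this Tsuji–Trost deallylation zerovalent palladium ionises only the aryl allyl ether and morpholine traps the allyl unit, while the C-allyl group, the benzyl ethers and the carbinol centre are inert under these neutral conditions.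

Step 9
Reactants: 13 2-allyl-3,5-bis(benzyloxy)-6-[(3R)-3-[4-(benzyloxy)phenyl]-3-hydroxypropyl]phenol
Product: 14 (2S)-8-allyl-5,7-bis(benzyloxy)-2-[4-(benzyloxy)phenyl]chromane
Conditions: PPh3 (1.5 equiv), DIAD (1.5 equiv), THF (dilute), 0 °C
Reagents that add atoms: none
Why: In this intramolecular Mitsunobu etherification the phenol displaces the oxyphosphonium-activated (R) carbinol by SN2 with inversion, closing ring F and giving the (2S) configuration of the target.

Step 10
Reactants: 14 (2S)-8-allyl-5,7-bis(benzyloxy)-2-[4-(benzyloxy)phenyl]chromane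
Product: 16 2-[(2S)-5,7-bis(benzyloxy)-2-[4-(benzyloxy)phenyl]chroman-8-yl]acetaldehyde, via vicinal diol 15 (not isolated)
Conditions: OsO4 (2 mol %), NaIO4 (4 equiv), 2,6-lutidine, 1,4-dioxane/H2O (3:1), rt
Reagents that add atoms: osmium tetroxide O=[Os](=O)(=O)=O (catalytic oxygen donor), sodium periodate [Na+].[O-]I(=O)(=O)=O (terminal oxidant that re-forms it)
Why: In this Lemieux–Johnson oxidation the only alkene is dihydroxylated and the diol cleaved by periodate, which turns the allyl group into the CH2–CHO unit that becomes C3 and C4 of ring C, under conditions that do not affect aryl ethers or C2.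

Step 11
Reactants: 17 1,3,5-tris(benzyloxy)benzene
Product: 18 2-bromo-1,3,5-tris(benzyloxy)benzene
Conditions: NBS (1.0 equiv), CH2Cl2, −20 to 0 °C
Reagents that add atoms: N-bromosuccinimide O=C1CCC(=O)N1Br
Why: Electrophilic aromatic bromination of a symmetric arene with three equivalent ring positions gives a single monobromide when one equivalent is used at low temperature.

Step 12
Reactants: 16 2-[(2S)-5,7-bis(benzyloxy)-2-[4-(benzyloxy)phenyl]chroman-8-yl]acetaldehyde; 18 2-bromo-1,3,5-tris(benzyloxy)benzene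
Product: 21 2-[(2S)-5,7-bis(benzyloxy)-2-[4-(benzyloxy)phenyl]chroman-8-yl]-1-[2,4,6-tris(benzyloxy)phenyl]ethan-1-ol, via aryllithium 19 (not isolated), via arylcerium dichloride 20 (not isolated)
Conditions: 18 (1.5 equiv), n-BuLi, THF, −78 °C; anhydrous CeCl3, −78 °C; then 16, −78 °C; water quench
Reagents that add atoms: none
Why: Bromine–lithium exchange followed by transmetalation gives a weakly basic, strongly nucleophilic organocerium (Imamoto conditions) that adds 1,2 to the enolisable arylacetaldehyde instead of deprotonating it, and the new carbinol centre is irrelevant because it is oxidised in the next step.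

Step 13
Reactants: 21 2-[(2S)-5,7-bis(benzyloxy)-2-[4-(benzyloxy)phenyl]chroman-8-yl]-1-[2,4,6-tris(benzyloxy)phenyl]ethan-1-ol
Product: 22 2-[(2S)-5,7-bis(benzyloxy)-2-[4-(benzyloxy)phenyl]chroman-8-yl]-1-[2,4,6-tris(benzyloxy)phenyl]ethan-1-one
Conditions: Dess–Martin periodinane (1.5 equiv), pyridine (5 equiv), CH2Cl2, 0 °C to rt
Reagents that add atoms: none
Why: Dess–Martin oxidation under pyridine buffering converts the acid-sensitive electron-rich benzylic alcohol into the deoxybenzoin without ionising it or the flavan.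

Step 14
Reactants: 22 2-[(2S)-5,7-bis(benzyloxy)-2-[4-(benzyloxy)phenyl]chroman-8-yl]-1-[2,4,6-tris(benzyloxy)phenyl]ethan-1-one
Product: 23 1-[2,4-bis(benzyloxy)-6-hydroxyphenyl]-2-[(2S)-5,7-bis(benzyloxy)-2-[4-(benzyloxy)phenyl]chroman-8-yl]ethan-1-one
Conditions: BCl3 (1.2 equiv, 1 M in CH2Cl2), CH2Cl2, −78 °C, 30 min; water quench
Reagents that add atoms: none
Why: In this chelation-controlled mono-debenzylation BCl3 is held between the ketone oxygen and one ortho benzyl ether and cleaves only that ether at −78 °C, after which the boron phenoxide chelate protects the second ortho ether and the non-chelating ethers, including the flavan oxygen, react far more slowly.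

Step 15
Reactants: 23 1-[2,4-bis(benzyloxy)-6-hydroxyphenyl]-2-[(2S)-5,7-bis(benzyloxy)-2-[4-(benzyloxy)phenyl]chroman-8-yl]ethan-1-one; 24 4-(benzyloxy)benzoyl chloride
Product: 25 3,5-bis(benzyloxy)-2-{2-[(2S)-5,7-bis(benzyloxy)-2-[4-(benzyloxy)phenyl]chroman-8-yl]acetyl}phenyl 4-(benzyloxy)benzoate
Conditions: 24 (1.3 equiv), pyridine, DMAP (cat.), 50 °C
Reagents that add atoms: none
Why: O-acylation (esterification) of the freed phenol places the aroyl group next to the acidic benzylic ketone methylene for the acyl transfer.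

Step 16
Reactants: 25 3,5-bis(benzyloxy)-2-{2-[(2S)-5,7-bis(benzyloxy)-2-[4-(benzyloxy)phenyl]chroman-8-yl]acetyl}phenyl 4-(benzyloxy)benzoate
Product: 27 5,7-bis(benzyloxy)-2-[4-(benzyloxy)phenyl]-3-[(2S)-5,7-bis(benzyloxy)-2-[4-(benzyloxy)phenyl]chroman-8-yl]-4H-chromen-4-one, via 1,3-diketone 26 (not isolated)
Conditions: LiN(SiMe3)2 (3 equiv), THF, −78 to 0 °C; AcOH quench; then PPTS (0.2 equiv), 4 Å MS, toluene, 60 °C
Reagents that add atoms: none
Why: In this Baker–Venkataraman rearrangement (an intramolecular Claisen condensation) the ketone enolate takes the aroyl group from the phenol oxygen, and the hemiketal of 26 then loses water under weak acid to give the aromatic pyranone ring C without ionising the C2–O bond of the flavan.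

Step 17
Reactants: 27 5,7-bis(benzyloxy)-2-[4-(benzyloxy)phenyl]-3-[(2S)-5,7-bis(benzyloxy)-2-[4-(benzyloxy)phenyl]chroman-8-yl]-4H-chromen-4-one
Product: 28 daphnodorin D2
Conditions: H2 (1 atm), 10% Pd/C, THF/MeOH (1:1), rt
Reagents that add atoms: none
Why: Catalytic hydrogenolysis cleaves all six O-benzyl groups under neutral conditions, so the (2S) centre cannot epimerise through a quinone methide or benzylic cation, while the tetrasubstituted chromone double bond and the cyclic benzylic ether are not reduced at 1 atm.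

## Compound list

1 | 2,4,6-trihydroxybenzaldehyde | O=Cc1c(O)cc(O)cc1O | starting material
2 | 2,4-bis(benzyloxy)-6-hydroxybenzaldehyde | O=Cc1c(O)cc(OCc2ccccc2)cc1OCc1ccccc1 | intermediate
3 | allyl bromide | C=CCBr | starting material
4 | 2-(allyloxy)-4,6-bis(benzyloxy)benzaldehyde | O=Cc1c(OCC=C)cc(OCc2ccccc2)cc1OCc1ccccc1 | intermediate
5 | 5-allyl-2,4-bis(benzyloxy)-6-oxocyclohexa-1,3-diene-1-carbaldehyde (ortho-dienone, racemic) | O=CC1=C(OCc2ccccc2)C=C(OCc2ccccc2)C(CC=C)C1=O | intermediate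
6 | 3-allyl-4,6-bis(benzyloxy)-2-hydroxybenzaldehyde | O=Cc1c(O)c(CC=C)c(OCc2ccccc2)cc1OCc1ccccc1 | intermediate
7 | 3-allyl-2-(allyloxy)-4,6-bis(benzyloxy)benzaldehyde | O=Cc1c(OCC=C)c(CC=C)c(OCc2ccccc2)cc1OCc1ccccc1 | intermediate
8 | 1-[4-(benzyloxy)phenyl]ethan-1-one | CC(=O)c1ccc(OCc2ccccc2)cc1 | starting material
9 | 3-[3-allyl-2-(allyloxy)-4,6-bis(benzyloxy)phenyl]-1-[4-(benzyloxy)phenyl]-3-hydroxypropan-1-one (racemic aldol adduct) | O=C(CC(O)c1c(OCC=C)c(CC=C)c(OCc2ccccc2)cc1OCc1ccccc1)c1ccc(OCc2ccccc2)cc1 | intermediate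
10 | (E)-3-[3-allyl-2-(allyloxy)-4,6-bis(benzyloxy)phenyl]-1-[4-(benzyloxy)phenyl]prop-2-en-1-one | O=C(/C=C/c1c(OCC=C)c(CC=C)c(OCc2ccccc2)cc1OCc1ccccc1)c1ccc(OCc2ccccc2)cc1 | intermediate
11 | 3-[3-allyl-2-(allyloxy)-4,6-bis(benzyloxy)phenyl]-1-[4-(benzyloxy)phenyl]propan-1-one | O=C(CCc1c(OCC=C)c(CC=C)c(OCc2ccccc2)cc1OCc1ccccc1)c1ccc(OCc2ccccc2)cc1 | intermediate
12 | (1R)-3-[3-allyl-2-(allyloxy)-4,6-bis(benzyloxy)phenyl]-1-[4-(benzyloxy)phenyl]propan-1-ol | O[C@H](CCc1c(OCC=C)c(CC=C)c(OCc2ccccc2)cc1OCc1ccccc1)c1ccc(OCc2ccccc2)cc1 | intermediate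
13 | 2-allyl-3,5-bis(benzyloxy)-6-[(3R)-3-[4-(benzyloxy)phenyl]-3-hydroxypropyl]phenol | O[C@H](CCc1c(O)c(CC=C)c(OCc2ccccc2)cc1OCc1ccccc1)c1ccc(OCc2ccccc2)cc1 | intermediate
14 | (2S)-8-allyl-5,7-bis(benzyloxy)-2-[4-(benzyloxy)phenyl]chromane | C=CCc1c(OCc2ccccc2)cc(OCc2ccccc2)c2c1O[C@H](c1ccc(OCc3ccccc3)cc1)CC2 | intermediate
15 | 3-[(2S)-5,7-bis(benzyloxy)-2-[4-(benzyloxy)phenyl]chroman-8-yl]propane-1,2-diol (both carbinol epimers) | OCC(O)Cc1c(OCc2ccccc2)cc(OCc2ccccc2)c2c1O[C@H](c1ccc(OCc3ccccc3)cc1)CC2 | intermediate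
16 | 2-[(2S)-5,7-bis(benzyloxy)-2-[4-(benzyloxy)phenyl]chroman-8-yl]acetaldehyde | O=CCc1c(OCc2ccccc2)cc(OCc2ccccc2)c2c1O[C@H](c1ccc(OCc3ccccc3)cc1)CC2 | intermediate
17 | 1,3,5-tris(benzyloxy)benzene | c1ccc(COc2cc(OCc3ccccc3)cc(OCc3ccccc3)c2)cc1 | starting material
18 | 2-bromo-1,3,5-tris(benzyloxy)benzene | Brc1c(OCc2ccccc2)cc(OCc2ccccc2)cc1OCc1ccccc1 | intermediate
19 | [2,4,6-tris(benzyloxy)phenyl]lithium | [Li]c1c(OCc2ccccc2)cc(OCc2ccccc2)cc1OCc1ccccc1 | intermediate
20 | [2,4,6-tris(benzyloxy)phenyl]cerium dichloride | Cl[Ce](Cl)c1c(OCc2ccccc2)cc(OCc2ccccc2)cc1OCc1ccccc1 | intermediate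
21 | 2-[(2S)-5,7-bis(benzyloxy)-2-[4-(benzyloxy)phenyl]chroman-8-yl]-1-[2,4,6-tris(benzyloxy)phenyl]ethan-1-ol (both carbinol epimers) | OC(Cc1c(OCc2ccccc2)cc(OCc2ccccc2)c2c1O[C@H](c1ccc(OCc3ccccc3)cc1)CC2)c1c(OCc2ccccc2)cc(OCc2ccccc2)cc1OCc1ccccc1 | intermediate
22 | 2-[(2S)-5,7-bis(benzyloxy)-2-[4-(benzyloxy)phenyl]chroman-8-yl]-1-[2,4,6-tris(benzyloxy)phenyl]ethan-1-one | O=C(Cc1c(OCc2ccccc2)cc(OCc2ccccc2)c2c1O[C@H](c1ccc(OCc3ccccc3)cc1)CC2)c1c(OCc2ccccc2)cc(OCc2ccccc2)cc1OCc1ccccc1 | intermediate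
23 | 1-[2,4-bis(benzyloxy)-6-hydroxyphenyl]-2-[(2S)-5,7-bis(benzyloxy)-2-[4-(benzyloxy)phenyl]chroman-8-yl]ethan-1-one | O=C(Cc1c(OCc2ccccc2)cc(OCc2ccccc2)c2c1O[C@H](c1ccc(OCc3ccccc3)cc1)CC2)c1c(O)cc(OCc2ccccc2)cc1OCc1ccccc1 | intermediate
24 | 4-(benzyloxy)benzoyl chloride | O=C(Cl)c1ccc(OCc2ccccc2)cc1 | starting material
25 | 3,5-bis(benzyloxy)-2-{2-[(2S)-5,7-bis(benzyloxy)-2-[4-(benzyloxy)phenyl]chroman-8-yl]acetyl}phenyl 4-(benzyloxy)benzoate | O=C(Oc1cc(OCc2ccccc2)cc(OCc2ccccc2)c1C(=O)Cc1c(OCc2ccccc2)cc(OCc2ccccc2)c2c1O[C@H](c1ccc(OCc3ccccc3)cc1)CC2)c1ccc(OCc2ccccc2)cc1 | intermediate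
26 | 1-[2,4-bis(benzyloxy)-6-hydroxyphenyl]-3-[4-(benzyloxy)phenyl]-2-[(2S)-5,7-bis(benzyloxy)-2-[4-(benzyloxy)phenyl]chroman-8-yl]propane-1,3-dione (methine epimers, in equilibrium with its cyclic hemiketal) | O=C(c1ccc(OCc2ccccc2)cc1)C(C(=O)c1c(O)cc(OCc2ccccc2)cc1OCc1ccccc1)c1c(OCc2ccccc2)cc(OCc2ccccc2)c2c1O[C@H](c1ccc(OCc3ccccc3)cc1)CC2 | intermediate
27 | 5,7-bis(benzyloxy)-2-[4-(benzyloxy)phenyl]-3-[(2S)-5,7-bis(benzyloxy)-2-[4-(benzyloxy)phenyl]chroman-8-yl]-4H-chromen-4-one | O=c1c(-c2c(OCc3ccccc3)cc(OCc3ccccc3)c3c2O[C@H](c2ccc(OCc4ccccc4)cc2)CC3)c(-c2ccc(OCc3ccccc3)cc2)oc2cc(OCc3ccccc3)cc(OCc3ccccc3)c12 | intermediate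
28 | daphnodorin D2, 5,7-dihydroxy-2-(4-hydroxyphenyl)-3-[(2S)-5,7-dihydroxy-2-(4-hydroxyphenyl)chroman-8-yl]-4H-chromen-4-one | O=c1c(-c2c(O)cc(O)c3c2O[C@H](c2ccc(O)cc2)CC3)c(-c2ccc(O)cc2)oc2cc(O)cc(O)c12 | target

## Totals and risks

Total step count: 17. Longest linear sequence: 16 steps (steps 1–10 and 12–17, from compound 1); step 11 is a one-step side branch.

The three steps most likely to fail:

Step 9 (Mitsunobu closure). The carbinol carries a 4-benzyloxyphenyl group, so partial ionisation can compete with SN2 and erode the ee. The fallback sets out from aldehyde 7 and comes back at flavan 14, carrying ring E as an aryl bromide that cannot stabilise a benzylic cation. Claisen–Schmidt condensation of 7 with 4'-bromoacetophenone (KOH, EtOH/THF) gives the (E)-bromochalcone F1. Reduction with [(Ph3P)CuH]6 gives the saturated bromo ketone F2. Transfer hydrogenation with RuCl[(R,R)-TsDPEN](p-cymene) gives the (R)-bromo carbinol F3. Pd(PPh3)4/morpholine deallylation gives the phenol carbinol F4. PPh3/DIAD closure gives the (2S)-2-(4-bromophenyl)flavan F5. Palladium-catalysed C–O coupling of F5 with benzyl alcohol ([(allyl)PdCl]2, RockPhos, Cs2CO3, toluene, 90 °C) then gives 14.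

Step 12 (organocerium addition). The arylacetaldehyde 16 is prone to enolisation and self-condensation, and carbinol 21 is acid-sensitive. The fallback sets out from 16 and comes back at ketone 22, replacing addition/oxidation by acylation. Pinnick oxidation (NaClO2, NaH2PO4, 2-methyl-2-butene, t-BuOH/H2O) gives the arylacetic acid F6. Coupling with N,O-dimethylhydroxylamine hydrochloride (EDC, HOBt, i-Pr2NEt, CH2Cl2) gives the Weinreb amide F7. Aryllithium 19 (from 18 and n-BuLi, THF, −78 °C) then acylates F7 to give 22 directly, so step 13 is skipped.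

Step 16 (Baker–Venkataraman and cyclodehydration). The acyl group must move onto a carbon flanked by a 2,6-disubstituted aryl ring, and the dehydration must be done with weak acid to protect C2. The fallback sets out from phenol ketone 23 and comes back at flavone 27, replacing acyl transfer by an aldol route. Piperidine-catalysed aldol condensation and oxa-Michael closure of 23 with 4-(benzyloxy)benzaldehyde (EtOH/toluene, reflux) gives the trans-2,3-diarylchroman-4-one F8. Dehydrogenation of F8 with catalytic iodine in DMSO (100 °C) gives 27.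

## Further compounds

F1 | step 9 | (E)-3-[3-allyl-2-(allyloxy)-4,6-bis(benzyloxy)phenyl]-1-(4-bromophenyl)prop-2-en-1-one | O=C(/C=C/c1c(OCC=C)c(CC=C)c(OCc2ccccc2)cc1OCc1ccccc1)c1ccc(Br)cc1
F2 | step 9 | 3-[3-allyl-2-(allyloxy)-4,6-bis(benzyloxy)phenyl]-1-(4-bromophenyl)propan-1-one | O=C(CCc1c(OCC=C)c(CC=C)c(OCc2ccccc2)cc1OCc1ccccc1)c1ccc(Br)cc1
F3 | step 9 | (1R)-3-[3-allyl-2-(allyloxy)-4,6-bis(benzyloxy)phenyl]-1-(4-bromophenyl)propan-1-ol | O[C@H](CCc1c(OCC=C)c(CC=C)c(OCc2ccccc2)cc1OCc1ccccc1)c1ccc(Br)cc1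
F4 | step 9 | 2-allyl-3,5-bis(benzyloxy)-6-[(3R)-3-(4-bromophenyl)-3-hydroxypropyl]phenol | O[C@H](CCc1c(O)c(CC=C)c(OCc2ccccc2)cc1OCc1ccccc1)c1ccc(Br)cc1
F5 | step 9 | (2S)-8-allyl-5,7-bis(benzyloxy)-2-(4-bromophenyl)chromane | C=CCc1c(OCc2ccccc2)cc(OCc2ccccc2)c2c1O[C@H](c1ccc(Br)cc1)CC2
F6 | step 12 | 2-[(2S)-5,7-bis(benzyloxy)-2-[4-(benzyloxy)phenyl]chroman-8-yl]acetic acid | OC(=O)Cc1c(OCc2ccccc2)cc(OCc2ccccc2)c2c1O[C@H](c1ccc(OCc3ccccc3)cc1)CC2
F7 | step 12 | 2-[(2S)-5,7-bis(benzyloxy)-2-[4-(benzyloxy)phenyl]chroman-8-yl]-N-methoxy-N-methylacetamide | CON(C)C(=O)Cc1c(OCc2ccccc2)cc(OCc2ccccc2)c2c1O[C@H](c1ccc(OCc3ccccc3)cc1)CC2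
F8 | step 16 | trans-5,7-bis(benzyloxy)-2-[4-(benzyloxy)phenyl]-3-[(2S)-5,7-bis(benzyloxy)-2-[4-(benzyloxy)phenyl]chroman-8-yl]chroman-4-one (both trans diastereomers) | O=C1c2c(OCc3ccccc3)cc(OCc3ccccc3)cc2OC(c2ccc(OCc3ccccc3)cc2)C1c1c(OCc2ccccc2)cc(OCc2ccccc2)c2c1O[C@H](c1ccc(OCc3ccccc3)cc1)CC2
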